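The earlier runs and the new flask are calculated with constants of no real substance; the scatter is artificial.

The tempting mistake on this flask is to run one exponential through the first readings and read the asked time off it.

| flask | substrate | gas phase | remark | time |
|---|---|---|---|---|
| Sunday's | 0.041 M | 29 mM (held) | run made earlier |  |
| Thursday's | 0.061 M | 29 mM (held) | run made earlier |  |
| flask | 0.082 M | 29 mM (held) |  | 6.0 h |

| run | time / h | target / % |
|---|---|---|
| Sunday's | 0.833 | 15 |
| Sunday's | 2.50 | 35 |
| Sunday's | 5.00 | 48 |
| Sunday's | 8.00 | 56 |
| Thursday's | 0.833 | 10 |
| Thursday's | 2.50 | 30 |
| Thursday's | 5.00 | 40 |
| Thursday's | 8.00 | 50 |

(standard deviation of a reading: 2 percentage points)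

- red: doubling the saturation concentration of gas phase, all else as stated
- violet: doubling the transfer coefficient of the gas phase, all else as stated

- the numbers in the tables scatter by 2 percentage points (one standard deviation)
- at the start none of the gas phase is in solution

- amount of target at 6.0 h, in percent of the substrate charged
- the change that raises the amount of target at 6.0 h, in percent of the substrate charged most ("none" if none brings more than 2 percentage points) (red / violet / none)
- amount of target at 6.0 h, in percent of the substrate charged, after red

With the gas held, take target at the start to form in proportion to the substrate present (pseudo-first-order). That rate integrates to a curve: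

target share = 1 − exp(−start constant × time)

The start constant, the mean from the first readings of both runs, is 0.161 /h, a half-time of 4.31 h.

At 2.50 h the curve gives 33.1%, between the readings of 35% and 30%. By 5.00 h, past the half-time, it runs ahead: 55.2% against 48% and 40%. By 8.00 h it gives 72.4% against 56% and 50%. This reckoning takes the shortfall as proportional to the charge, averages it over both runs and interpolates it in a straight line between the two reading times:

shortfall per charge: 2.13 /M at 5.00 h, 3.83 /M at 8.00 h, 2.70 /M at 6.0 h

flask: 61.9% − 22 percentage points = 39.8%

red, taking the constant to double with the gas level and the shortfall to stay as it is: 63.3%

This reckoning puts no figure on violet; it chooses red, with a gain of 24 points by its own assumptions. The forecast gives 37% for the flask and 53% after red, the change it prefers on the ground that “Doubling saturation raises both driving force and dissolved level”. Both its figures are lower than this reckoning's.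

The flask gives 41.5%. Red gains 19 points and reaches 60.6%, while violet gains 0.23 points.

    dissolved gas → decomposed reagent (k = 0.120 /h)
    gas phase ⇌ dissolved gas, rate k2*(csat - [dissolved gas]) (kL = 29.0 /h)
    substrate + dissolved gas → target (k = 6.60 /M/h)
    substrate → side product A (k = 0.0300 /h)
    substrate + target → side product B (k = 2.70 /M/h)

The curve's 61.9% stands 20 points above this flask. At 6.00 h in this flask, the path to target uses substrate 2.1 times as fast as the path from substrate and target to side product B.

In the neighbour flask read at 1.5 h, the start constant gives 21.5%. The computed neighbour flask holds 20.3% of target.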